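**Retrosynthetic overview**
1. Didemnidine B ⇒ N8-Boc ketoamide in which N1 and N4 of the spermidine chain are tied together by one CH2 unit. Boc loss and excision of this tether are the last operations.
2. Key disconnection: three bonds of that ketoamide are cut at once (C3–CO, CO–CO, CO–N). This leads to the C3–H of 6-bromoindole, two CO and the ring N–H of the masked spermidine (one-flask iodination and Pd double carbonylation, no oxalyl chloride).
3. Masked amine ⇒ spermidine + formaldehyde, then a primary-selective Boc on N8. The aminal fixes the N1/N8 regiochemistry and turns N1 into a cyclic secondary amine, the amine class that gives the best ketoamide selectivity.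
4. Rings: the indole is bought intact. The only ring made is the temporary hexahydropyrimidine (step 1), which is opened again in step 4.

Assumption: the target SMILES has no stereocentre and no stereogenic double bond, so the compound is achiral and nothing has to be set or preserved. Spermidine numbering is N1 (aminopropyl end), N4, N8 (aminobutyl end).

**Step 1**
Reactants: 1 spermidine
Product: 2 4-(tetrahydropyrimidin-1(2H)-yl)butan-1-amine
Conditions: 37% aq. HCHO (1.0 equiv), H2O, 0 °C to rt, 1 h; extract CHCl3
Reagents that add atoms: formaldehyde, C=O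
Why: Aminal cyclocondensation, in which one equivalent of formaldehyde is taken up by the N1/N4 1,3-diamine pair because only this pair can close a strain-free six-membered ring, leaving N8 as the only primary amine and creating no stereocentre.

**Step 2**
Reactants: 2 4-(tetrahydropyrimidin-1(2H)-yl)butan-1-amine
Product: 3 tert-butyl [4-(tetrahydropyrimidin-1(2H)-yl)butyl]carbamate
Conditions: t-BuOCO2Ph (1.0 equiv), CH2Cl2, rt, 16 h; wash 1 M NaOH
Reagents that add atoms: tert-butyl phenyl carbonate, CC(C)(C)OC(=O)Oc1ccccc1
Why: Chemoselective Boc protection, in which the weakly electrophilic aryl carbonate reacts with the unhindered, more basic primary amine and not with the less nucleophilic secondary aminal N–H, a selectivity well established for polyamines.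

**Step 3**
Reactants: 4 6-bromo-1H-indole; 3 tert-butyl [4-(tetrahydropyrimidin-1(2H)-yl)butyl]carbamate
Product: 6 tert-butyl (4-{3-[2-(6-bromo-1H-indol-3-yl)-2-oxoacetyl]tetrahydropyrimidin-1(2H)-yl}butyl)carbamate, via 6-bromo-3-iodo-1H-indole 5 (not isolated)
Conditions: I2 (1.0 equiv), K2CO3 (3 equiv), DMF, rt, dark, 1 h; then 3 (1.5 equiv), Pd(OAc)2 (5 mol %), P(t-Bu)3·HBF4 (10 mol %), CO (10 bar), 40 °C, 16 h
Reagents that add atoms: carbon monoxide, [C-]#[O+] (2 equiv, both C=O units of the glyoxyl bridge); iodine, [I][I] (iodine atom of 5 only, gone in 6)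
Why: Electrophilic C3 iodination followed by palladium-catalysed double aminocarbonylation of the aryl iodide, in which zerovalent palladium inserts into the weak C3–I bond and leaves C6–Br alone at 40 °C under CO, CO insertion gives an electron-rich aroyl complex that resists direct aminolysis, and the cyclic secondary amine therefore attacks a second coordinated CO so that aroyl–carbamoyl reductive elimination delivers the α-ketoamide.

**Step 4**
Reactants: 6 tert-butyl (4-{3-[2-(6-bromo-1H-indol-3-yl)-2-oxoacetyl]tetrahydropyrimidin-1(2H)-yl}butyl)carbamate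
Product: 7 tert-butyl {4-[(3-{[2-(6-bromo-1H-indol-3-yl)-2-oxoacetyl]amino}propyl)amino]butyl}carbamate (N8-Boc-didemnidine B)
Conditions: CH2(CO2H)2 (3 equiv), pyridine (5 equiv), EtOH, reflux, 3 h; aq. Na2CO3 work-up
Reagents that add atoms: none
Why: Knoevenagel–Doebner formaldehyde transfer, the established way to open N-acylated spermidine hexahydropyrimidines, in which the buffered medium lets the N-acyl aminal ionise to the N4 methyleneiminium ion (the ketoamide nitrogen is a good leaving group) and malonic acid removes the CH2 unit irreversibly, while the Boc group, the vinylogous-amide ketone and the aryl bromide are untouched.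

**Step 5**
Reactants: 7 tert-butyl {4-[(3-{[2-(6-bromo-1H-indol-3-yl)-2-oxoacetyl]amino}propyl)amino]butyl}carbamate
Product: 9 didemnidine B, via didemnidine B dihydrochloride 8 (not isolated)
Conditions: 4 M HCl in 1,4-dioxane, CH2Cl2, 0 °C to rt, 2 h; evaporate; NaOH (2.0 equiv), MeOH, 0 °C; evaporate, take up in CH2Cl2/MeOH 9:1, filter
Reagents that add atoms: hydrogen chloride, Cl (chloride of 8 only, gone in 9)
Why: Acidolytic Boc cleavage by tert-butyl cation fragmentation and decarboxylation followed by simple neutralisation, tolerated because the 3-acylindole is too electron-poor to be tert-butylated and the ketoamide and aryl bromide are acid-stable.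

**Compound list**
1 | spermidine, N1-(3-aminopropyl)butane-1,4-diamine | NCCCCNCCCN | starting material
2 | 4-(tetrahydropyrimidin-1(2H)-yl)butan-1-amine, also called 1-(4-aminobutyl)hexahydropyrimidine | NCCCCN1CCCNC1 | intermediate
3 | tert-butyl [4-(tetrahydropyrimidin-1(2H)-yl)butyl]carbamate | CC(C)(C)OC(=O)NCCCCN1CCCNC1 | intermediate
4 | 6-bromo-1H-indole | Brc1ccc2cc[nH]c2c1 | starting material
5 | 6-bromo-3-iodo-1H-indole | Ic1c[nH]c2cc(Br)ccc12 | intermediate
6 | tert-butyl (4-{3-[2-(6-bromo-1H-indol-3-yl)-2-oxoacetyl]tetrahydropyrimidin-1(2H)-yl}butyl)carbamate | CC(C)(C)OC(=O)NCCCCN1CCCN(C1)C(=O)C(=O)c1c[nH]c2cc(Br)ccc12 | intermediate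
7 | tert-butyl {4-[(3-{[2-(6-bromo-1H-indol-3-yl)-2-oxoacetyl]amino}propyl)amino]butyl}carbamate | CC(C)(C)OC(=O)NCCCCNCCCNC(=O)C(=O)c1c[nH]c2cc(Br)ccc12 | intermediate
8 | didemnidine B dihydrochloride | NCCCCNCCCNC(=O)C(=O)c1c[nH]c2cc(Br)ccc12.Cl.Cl | intermediate
9 | didemnidine B, N-{3-[(4-aminobutyl)amino]propyl}-2-(6-bromo-1H-indol-3-yl)-2-oxoacetamide (achiral) | NCCCCNCCCNC(=O)C(=O)c1c[nH]c2cc(Br)ccc12 | target

**Total step count:** 5
**Longest linear sequence:** 5 steps (1 → 2 → 3 → 6 → 7 → 9). Compound 4 enters unmodified at step 3.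

**Steps most likely to fail**

Step 3. The risks are single carbonylation to the indole-3-carboxamide, loss of iodine from the unprotected 5, and sluggish oxidative addition under CO pressure. The fallback sets out from 4 and comes back to the route at 6. The CO chemistry is given up and 4 is acylated at C3 with oxalyl chloride in Et2O at 0 °C (Speeter–Anthony acylation), which precipitates 2-(6-bromo-1H-indol-3-yl)-2-oxoacetyl chloride F1. The solid is added to 3 and i-Pr2NEt in THF at 0 °C, where the ring N–H of 3 is acylated to give 6.

Step 4. The risks are that the freed N4 is alkylated by the departing carbon fragment (decarboxylation of the Mannich base or aza-Michael addition) and that ring opening stalls. The fallback sets out from 4 and comes back to the route at 8. The methylene tether is dropped altogether. Compound 4 is taken through 5 under the conditions of step 3, with purchased tert-butyl (3-aminopropyl)[4-(tert-butoxycarbonylamino)butyl]carbamate, CC(C)(C)OC(=O)NCCCCN(CCCN)C(=O)OC(C)(C)C, in place of 3. This gives tert-butyl (3-{[2-(6-bromo-1H-indol-3-yl)-2-oxoacetyl]amino}propyl)[4-(tert-butoxycarbonylamino)butyl]carbamate F2, in which N4 carries a carbamate and not an aminal carbon. Treatment with 4 M HCl in dioxane removes both Boc groups in one operation and gives 8, which is neutralised as in step 5.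

Step 2. The risks are a second carbamate on the ring N–H and scrambling of the aminal. The fallback sets out from 2 and comes back to the route at 6. N8 is masked by a reaction that only a primary amine can undergo. PhCHO (1.0 equiv) and MgSO4 in CH2Cl2 give (E)-N-benzylidene-4-(tetrahydropyrimidin-1(2H)-yl)butan-1-amine F3. This imine takes the place of 3 in step 3 and gives 1-(3-{4-[(E)-benzylideneamino]butyl}tetrahydropyrimidin-1(2H)-yl)-2-(6-bromo-1H-indol-3-yl)ethane-1,2-dione F4. Aqueous citric acid (10%) in THF at rt hydrolyses the imine to 1-[3-(4-aminobutyl)tetrahydropyrimidin-1(2H)-yl]-2-(6-bromo-1H-indol-3-yl)ethane-1,2-dione F5. Boc2O in CH2Cl2 then gives 6, because N8 is the only amine nitrogen left that can be acylated.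

**Further compounds**
F1 | step 3 | 2-(6-bromo-1H-indol-3-yl)-2-oxoacetyl chloride | O=C(Cl)C(=O)c1c[nH]c2cc(Br)ccc12
F2 | step 4 | tert-butyl (3-{[2-(6-bromo-1H-indol-3-yl)-2-oxoacetyl]amino}propyl)[4-(tert-butoxycarbonylamino)butyl]carbamate | CC(C)(C)OC(=O)NCCCCN(CCCNC(=O)C(=O)c1c[nH]c2cc(Br)ccc12)C(=O)OC(C)(C)C
F3 | step 2 | (E)-N-benzylidene-4-(tetrahydropyrimidin-1(2H)-yl)butan-1-amine | c1ccccc1/C=N/CCCCN1CCCNC1
F4 | step 2 | 1-(3-{4-[(E)-benzylideneamino]butyl}tetrahydropyrimidin-1(2H)-yl)-2-(6-bromo-1H-indol-3-yl)ethane-1,2-dione | c1ccccc1/C=N/CCCCN1CCCN(C1)C(=O)C(=O)c1c[nH]c2cc(Br)ccc12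
F5 | step 2 | 1-[3-(4-aminobutyl)tetrahydropyrimidin-1(2H)-yl]-2-(6-bromo-1H-indol-3-yl)ethane-1,2-dione | NCCCCN1CCCN(C1)C(=O)C(=O)c1c[nH]c2cc(Br)ccc12
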